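**Plan**
1. Retrosynthetic cuts, in order: C5–O with C4=C15 (singlet-oxygen ene reaction on a C4=C5 alkene); the C3 angelate, C8 acetate and C12 methyl ester (from a C3 ketone and a cis 8β,12-lactone); C7–C11 (intramolecular vinylogous Rauhut–Currier reaction of an O8 acrylate); C6=C7 (dehydrogenation); C4=C5 and C1–C10 (Robinson annulation with ethyl vinyl ketone).
2. Forward: ring B is the starting cyclohexanone 1; ring A is closed by Michael addition and aldol condensation (steps 1–2); a temporary lactone ring is closed across C7/C8 (step 7) and opened again (step 8); ring A is oxidised last (steps 9–11).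
3. Stereochemistry: C10 from the (R)-1-phenylethylamine imine; C8 from equatorial hydride delivery anti to the axial C10 methyl; C7 from the O8 tether; C3 from axial hydride attack; C5 from α-face attack of singlet oxygen anti to the C10 methyl.
4. Enabling feature: in ring B, O8 (on C8) and the acrylate carbon C11 (on C7) are cis-vicinal, so the target is a seco-8β,12-lactone. C7 is also the δ-carbon of the C3(=O)–C4=C5–C6=C7 dienone that ring-A annulation and dehydrogenation provide. Acrylic acid hung on O8 can therefore be closed onto C7 with a catalytic phosphine, bringing in C11–C13 at their final oxidation level.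

Key step: step 7

Remark: positions are given with eudesmane locants (C10 angular carbon, C14 its methyl, C15 on C4, C11–C13 on C7). Racemic 1 is taken as a catalogue compound. The sense of induction in step 1 is assigned by analogy with the established outcome for 2-methylcyclohexanone imines.

**Step 1**
Reactants: 1 rac-7-methyl-1,4-dioxaspiro[4.5]decan-8-one; 2 (R)-1-phenylethylamine; 3 ethyl vinyl ketone
Product: 6 (7R)-7-methyl-7-(3-oxopentyl)-1,4-dioxaspiro[4.5]decan-8-one, via ketimine 4 (not isolated), via Michael-adduct imine 5 (not isolated)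
Conditions: 2, TsOH (cat.), toluene, reflux (Dean–Stark); 3, THF, 40 °C; then 20% aq. AcOH, rt
Reagents that add atoms: water, O
Why: Deracemising Michael addition of a chiral imine through its more substituted secondary enamine tautomer: C10 attacks the enone in a compact aza-ene-like transition state on the face away from the phenyl group of the auxiliary, so both enantiomers of 1 should converge on the (R)-configured quaternary centre (10β-methyl), and aqueous acid then returns the ketone and the amine.

**Step 2**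
Reactants: 6
Product: 7 (4aR)-1,4a-dimethyl-4,4a,7,8-tetrahydronaphthalene-2,6(3H,5H)-dione 6-(ethylene ketal)
Conditions: NaOMe, MeOH, 60 °C
Reagents that add atoms: none
Why: Base-mediated intramolecular aldol condensation (ring-closing half of the Robinson annulation): the C4 enolate of the ethyl ketone adds to the C5 ketone and loss of water gives the conjugated C4=C5 enone, with the quaternary C10 untouched.

**Step 3**
Reactants: 7
Product: 8 (4aR)-1,4a-dimethyl-4,4a,7,8-tetrahydronaphthalene-2,6(3H,5H)-dione
Conditions: 1 M HCl, THF, rt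
Reagents that add atoms: water, O
Why: Acid-catalysed hydrolysis of the dioxolane frees the C8 ketone; the enone and C10 are not affected.

**Step 4**
Reactants: 8
Product: 9 (4aR,6S)-6-hydroxy-1,4a-dimethyl-4,4a,5,6,7,8-hexahydronaphthalen-2(3H)-one (8β-OH, cis to the C10 methyl)
Conditions: L-Selectride (1.05 equiv), THF, −78 °C; aq. NH4Cl
Reagents that add atoms: none
Why: Chemo- and diastereoselective hydride reduction: the saturated C8 ketone reacts far faster than the β,β-disubstituted enone, and the bulky hydride enters equatorially from the α face because the axial trajectory is blocked by the syn-axial C10 methyl, which should give the axial 8β-alcohol.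

**Step 5**
Reactants: 9
Product: 10 (2S,8aR)-5,8a-dimethyl-6-oxo-1,2,3,4,6,7,8,8a-octahydronaphthalen-2-yl prop-2-enoate
Conditions: acryloyl chloride, Et3N, DMAP (cat.), CH2Cl2, −20 → 0 °C
Reagents that add atoms: acryloyl chloride, C=CC(=O)Cl
Why: Base-mediated O-acylation of the secondary alcohol with an acid chloride; the C8–O bond is not broken, so the configuration is retained.

**Step 6**
Reactants: 10
Product: 11 (2R,8aR)-5,8a-dimethyl-6-oxo-1,2,6,7,8,8a-hexahydronaphthalen-2-yl prop-2-enoate (8β-acryloyloxy-4,6-dien-3-one)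
Conditions: chloranil (1.3 equiv), t-BuOH, reflux
Reagents that add atoms: none
Why: Quinone dehydrogenation of a Δ4-3-ketone: the 3,5-dienol gives up hydride from C7 to chloranil and loses a proton, which should give the linear 4,6-dien-3-one and make C7 the electrophilic δ-carbon; C8 and C10 are not touched, and the quinone also suppresses acrylate polymerisation.

**Step 7**
Reactants: 11
Product: 12 (3aR,8aR,9aR)-5,8a-dimethyl-3-methylidene-3a,4,7,8,8a,9-hexahydronaphtho[2,3-b]furan-2,6(3H,9aH)-dione (3-oxoeudesma-4,11(13)-dien-12,8β-olide)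
Conditions: PMe3 (0.3 equiv), t-AmOH, 0.02 M, rt
Reagents that add atoms: none
Why: Proposed new method: PMe3 should add reversibly to the unhindered acrylate terminus C13 to give a phosphonium ester enolate whose nucleophilic C11 is held by the O8 tether over C7, the δ-terminus of the C3(=O)–C4=C5–C6=C7 dienone; 1,6-addition forms C7–C11 and a dienolate, proton transfer through t-AmOH and E1cB loss of PMe3 restore the C11=C13 methylene and release the catalyst, and protonation at C6 (or base equilibration of any Δ5 isomer) returns the Δ4-enone. The closest known reaction type is the phosphine-catalysed intramolecular Rauhut–Currier cyclisation of 4-acryloyloxycyclohexadienones to cis-fused α-methylene-γ-butyrolactones (β-addition), extended here to the vinylogous δ-position, which is the established site of attack of soft nucleophiles on 4,6-dien-3-ones. The lactone ring closes in the 5-exo-trig mode. The one new stereocentre, C7, is controlled by the tether: delivery from the 8β (pseudoaxial) oxygen can only give the cis-fused lactone, so C11 ends β and H-7 α (7R). The step needs the phosphine to engage the acrylate and not the dienone, and C11 to attack C7 and not C5: phosphine addition to the dienone is reversible and leads only to a seven-membered closure, and C5 is fully substituted and likewise seven-membered from C11. No other group in 11 is electrophilic or acidic enough to intervene.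

**Step 8**
Reactants: 12
Product: 15 methyl 2-[(2R,3R,4aR)-3-acetoxy-4a,8-dimethyl-7-oxo-1,2,3,4,4a,5,6,7-octahydronaphthalen-2-yl]prop-2-enoate, via lithium hydroxy-carboxylate 13 (not isolated), via γ-hydroxy methyl ester 14 (not isolated)
Conditions: LiOH (1.05 equiv), THF/H2O, 0 °C; evaporate; MeI, DMF, rt; evaporate MeI; Ac2O, Et3N, DMAP, CH2Cl2, 0 °C → rt
Reagents that add atoms: lithium hydroxide, [Li+].[OH-]; iodomethane, CI; acetic anhydride, CC(=O)OC(C)=O
Why: Saponification of the cis-lactone, SN2 O-methylation of the carboxylate and acetylation of the freed axial 8β-hydroxyl, run without isolating the γ-hydroxy ester so that it cannot re-lactonise; no bond to C7 or C8 is broken, so both centres are kept, and the hydroxide also conjugates any Δ5 enone isomer carried over from step 7.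

**Step 9**
Reactants: 15
Product: 16 methyl 2-[(2R,3R,4aR,7S)-3-acetoxy-7-hydroxy-4a,8-dimethyl-1,2,3,4,4a,5,6,7-octahydronaphthalen-2-yl]prop-2-enoate (3β-OH)
Conditions: NaBH4, CeCl3·7H2O, MeOH, −78 °C
Reagents that add atoms: none
Why: Luche 1,2-reduction: cerium-activated borohydride attacks the enone carbonyl axially from the α face, anti to the C10 methyl, which should give the pseudo-equatorial 3β-alcohol (3S), while the acetate, the methyl ester and the 2-substituted acrylate are left at this temperature.

**Step 10**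
Reactants: 16
Product: 17 methyl 2-[(2R,3R,4aR,7S)-3-acetoxy-4a,8-dimethyl-7-{[(2Z)-2-methylbut-2-enoyl]oxy}-1,2,3,4,4a,5,6,7-octahydronaphthalen-2-yl]prop-2-enoate
Conditions: angelic acid, 2,4,6-trichlorobenzoyl chloride, Et3N, toluene, rt; then 16, DMAP, 60 °C
Reagents that add atoms: angelic acid [(2Z)-2-methylbut-2-enoic acid], C/C=C(/C)C(=O)O
Why: Yamaguchi esterification through the mixed 2,4,6-trichlorobenzoic anhydride, chosen because it acylates hindered secondary alcohols with little Z-to-E isomerisation of angelic acid; the C3–O bond is not broken, so 3β is retained.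

**Step 11**
Reactants: 17
Product: 19 methyl 8β-acetoxy-3β-angeloyloxy-5α-hydroxyeudesma-4(15),11(13)-dien-12-oate (target), via 5α-hydroperoxide 18 (not isolated)
Conditions: O2, tetraphenylporphyrin (cat.), white LED, CH2Cl2, 0 °C; then PPh3, 0 °C
Reagents that add atoms: oxygen, O=O
Why: Schenck ene reaction followed by reduction: singlet oxygen attacks only the electron-rich tetrasubstituted C4=C5 alkene (the conjugated angelate and acrylate are inert), from the α face anti to the axial C10 methyl, and abstracts a hydrogen of the C15 methyl group, which should place the hydroperoxide on C5 (5α) and move the alkene to C4=C15; triphenylphosphine then reduces the O–O bond without touching the C5–O bond.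

**Compound list**
1 | rac-7-methyl-1,4-dioxaspiro[4.5]decan-8-one | CC1CC2(CCC1=O)OCCO2 | starting material
2 | (R)-1-phenylethylamine | C[C@@H](N)c1ccccc1 | starting material
3 | ethyl vinyl ketone (pent-1-en-3-one) | CCC(=O)C=C | starting material
4 | (1R)-N-(7-methyl-1,4-dioxaspiro[4.5]decan-8-ylidene)-1-phenylethanamine (C7 epimers, in equilibrium with the enamine) | CC1CC2(CCC1=N[C@H](C)c3ccccc3)OCCO2 | intermediate
5 | (1R)-N-[(7R)-7-methyl-7-(3-oxopentyl)-1,4-dioxaspiro[4.5]decan-8-ylidene]-1-phenylethanamine | CCC(=O)CC[C@]1(C)CC2(CCC1=N[C@H](C)c3ccccc3)OCCO2 | intermediate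
6 | (7R)-7-methyl-7-(3-oxopentyl)-1,4-dioxaspiro[4.5]decan-8-one | CCC(=O)CC[C@]1(C)CC2(CCC1=O)OCCO2 | intermediate
7 | (4aR)-1,4a-dimethyl-4,4a,7,8-tetrahydronaphthalene-2,6(3H,5H)-dione 6-(ethylene ketal) | CC1=C2CCC3(OCCO3)C[C@@]2(C)CCC1=O | intermediate
8 | (4aR)-1,4a-dimethyl-4,4a,7,8-tetrahydronaphthalene-2,6(3H,5H)-dione | CC1=C2CCC(=O)C[C@@]2(C)CCC1=O | intermediate
9 | (4aR,6S)-6-hydroxy-1,4a-dimethyl-4,4a,5,6,7,8-hexahydronaphthalen-2(3H)-one | CC1=C2CC[C@H](O)C[C@@]2(C)CCC1=O | intermediate
10 | (2S,8aR)-5,8a-dimethyl-6-oxo-1,2,3,4,6,7,8,8a-octahydronaphthalen-2-yl prop-2-enoate | CC1=C2CC[C@H](OC(=O)C=C)C[C@@]2(C)CCC1=O | intermediate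
11 | (2R,8aR)-5,8a-dimethyl-6-oxo-1,2,6,7,8,8a-hexahydronaphthalen-2-yl prop-2-enoate | CC1=C2C=C[C@H](OC(=O)C=C)C[C@@]2(C)CCC1=O | intermediate
12 | (3aR,8aR,9aR)-5,8a-dimethyl-3-methylidene-3a,4,7,8,8a,9-hexahydronaphtho[2,3-b]furan-2,6(3H,9aH)-dione | CC1=C2C[C@H]3[C@@H](C[C@@]2(C)CCC1=O)OC(=O)C3=C | intermediate
13 | lithium 2-[(2R,3R,4aR)-3-hydroxy-4a,8-dimethyl-7-oxo-1,2,3,4,4a,5,6,7-octahydronaphthalen-2-yl]prop-2-enoate | C=C(C(=O)[O-])[C@H]1CC2=C(C)C(=O)CC[C@]2(C)C[C@H]1O.[Li+] | intermediate
14 | methyl 2-[(2R,3R,4aR)-3-hydroxy-4a,8-dimethyl-7-oxo-1,2,3,4,4a,5,6,7-octahydronaphthalen-2-yl]prop-2-enoate | C=C(C(=O)OC)[C@H]1CC2=C(C)C(=O)CC[C@]2(C)C[C@H]1O | intermediate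
15 | methyl 2-[(2R,3R,4aR)-3-acetoxy-4a,8-dimethyl-7-oxo-1,2,3,4,4a,5,6,7-octahydronaphthalen-2-yl]prop-2-enoate | C=C(C(=O)OC)[C@H]1CC2=C(C)C(=O)CC[C@]2(C)C[C@H]1OC(C)=O | intermediate
16 | methyl 2-[(2R,3R,4aR,7S)-3-acetoxy-7-hydroxy-4a,8-dimethyl-1,2,3,4,4a,5,6,7-octahydronaphthalen-2-yl]prop-2-enoate | C=C(C(=O)OC)[C@H]1CC2=C(C)[C@@H](O)CC[C@]2(C)C[C@H]1OC(C)=O | intermediate
17 | methyl 2-[(2R,3R,4aR,7S)-3-acetoxy-4a,8-dimethyl-7-{[(2Z)-2-methylbut-2-enoyl]oxy}-1,2,3,4,4a,5,6,7-octahydronaphthalen-2-yl]prop-2-enoate | C=C(C(=O)OC)[C@H]1CC2=C(C)[C@@H](OC(=O)/C(C)=C\C)CC[C@]2(C)C[C@H]1OC(C)=O | intermediate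
18 | methyl 2-[(2R,3R,4aR,7S,8aS)-3-acetoxy-8a-hydroperoxy-4a-methyl-8-methylidene-7-{[(2Z)-2-methylbut-2-enoyl]oxy}decahydronaphthalen-2-yl]prop-2-enoate | C=C(C(=O)OC)[C@H]1C[C@@]2(OO)C(=C)[C@@H](OC(=O)/C(C)=C\C)CC[C@]2(C)C[C@H]1OC(C)=O | intermediate
19 | methyl 2-[(2R,3R,4aR,7S,8aS)-3-acetoxy-8a-hydroxy-4a-methyl-8-methylidene-7-{[(2Z)-2-methylbut-2-enoyl]oxy}decahydronaphthalen-2-yl]prop-2-enoate (CNP0179024.1) | C=C(C(=O)OC)[C@H]1C[C@@]2(O)C(=C)[C@@H](OC(=O)/C(C)=C\C)CC[C@]2(C)C[C@H]1OC(C)=O | target

Total step count: 11. Longest linear sequence: 11 steps (from 1).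

**Steps most likely to fail**

1. Step 7 (Proposed new method). What may go wrong: the phosphonium enolate may fail to add to the δ-carbon, so that reversible phosphine addition to the dienone or oligomerisation of the acrylate outruns the 1,6-cyclisation. Fallback with known chemistry (stabilised-carbanion Michael addition and Horner–Wadsworth–Emmons methylenation), setting out from 9 and coming back at 12: 9 is esterified with diethylphosphonoacetic acid (DCC, DMAP, CH2Cl2) to the phosphonoacetate ester F1. F1 is dehydrogenated with chloranil as in step 6 to the dienone phosphonoacetate F2. Cs2CO3 (or DBU/LiCl) in MeCN should bring about the intramolecular 1,6-Michael addition of the phosphonate-stabilised carbanion to C7, giving the cis-fused α-phosphono lactone F3. Aqueous formaldehyde and K2CO3 then convert F3 into 12 by Horner–Wadsworth–Emmons methylenation.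

2. Step 6. What may go wrong: hydride abstraction from C7 may be slowed by the neighbouring acyloxy group, so that over-oxidation or thermal loss of acrylic acid competes. Fallback, setting out from 10 and coming back at 11: thermodynamic silylation (TBSOTf, Et3N, CH2Cl2, 0 °C) gives the 3-silyloxy-3,5-diene F4, and Saegusa–Ito oxidation of F4 (Pd(OAc)2, MeCN, rt) introduces the C6=C7 double bond under neutral conditions at room temperature to give 11.

3. Step 8. What may go wrong: the lactone may close again during methylation or acetylation of the γ-hydroxy ester. Fallback, setting out from 12 and coming back at 15, in which a free γ-hydroxy ester is never present: the carboxylate 13, made as in step 8, is silylated on both oxygens (TBSOTf, 2,6-lutidine, CH2Cl2) to the silyl ester silyl ether F5. A mild aqueous K2CO3 work-up cleaves only the silyl ester and gives the 8-O-silyl acid F6. TMSCHN2 (MeOH/toluene) gives the 8-O-silyl methyl ester F7. Ac2O with catalytic FeCl3 then exchanges the silyl ether directly for acetate to give 15.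

**Further compounds**
F1 | step 7 | (2S,8aR)-5,8a-dimethyl-6-oxo-1,2,3,4,6,7,8,8a-octahydronaphthalen-2-yl 2-(diethoxyphosphoryl)acetate | CC1=C2CC[C@H](OC(=O)CP(=O)(OCC)OCC)C[C@@]2(C)CCC1=O
F2 | step 7 | (2R,8aR)-5,8a-dimethyl-6-oxo-1,2,6,7,8,8a-hexahydronaphthalen-2-yl 2-(diethoxyphosphoryl)acetate | CC1=C2C=C[C@H](OC(=O)CP(=O)(OCC)OCC)C[C@@]2(C)CCC1=O
F3 | step 7 | diethyl [(3aS,8aR,9aR)-5,8a-dimethyl-2,6-dioxo-2,3,3a,4,6,7,8,8a,9,9a-decahydronaphtho[2,3-b]furan-3-yl]phosphonate (C3 epimers) | CC1=C2C[C@H]3[C@@H](C[C@@]2(C)CCC1=O)OC(=O)C3P(=O)(OCC)OCC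
F4 | step 6 | (2S,8aR)-6-[(tert-butyldimethylsilyl)oxy]-5,8a-dimethyl-1,2,3,7,8,8a-hexahydronaphthalen-2-yl prop-2-enoate | CC1=C(O[Si](C)(C)C(C)(C)C)CC[C@]2(C)C[C@@H](OC(=O)C=C)CC=C12
F5 | step 8 | tert-butyldimethylsilyl 2-[(2R,3R,4aR)-3-[(tert-butyldimethylsilyl)oxy]-4a,8-dimethyl-7-oxo-1,2,3,4,4a,5,6,7-octahydronaphthalen-2-yl]prop-2-enoate | C=C(C(=O)O[Si](C)(C)C(C)(C)C)[C@H]1CC2=C(C)C(=O)CC[C@]2(C)C[C@H]1O[Si](C)(C)C(C)(C)C
F6 | step 8 | 2-[(2R,3R,4aR)-3-[(tert-butyldimethylsilyl)oxy]-4a,8-dimethyl-7-oxo-1,2,3,4,4a,5,6,7-octahydronaphthalen-2-yl]prop-2-enoic acid | C=C(C(=O)O)[C@H]1CC2=C(C)C(=O)CC[C@]2(C)C[C@H]1O[Si](C)(C)C(C)(C)C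
F7 | step 8 | methyl 2-[(2R,3R,4aR)-3-[(tert-butyldimethylsilyl)oxy]-4a,8-dimethyl-7-oxo-1,2,3,4,4a,5,6,7-octahydronaphthalen-2-yl]prop-2-enoate | C=C(C(=O)OC)[C@H]1CC2=C(C)C(=O)CC[C@]2(C)C[C@H]1O[Si](C)(C)C(C)(C)C
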